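## Retrosynthetic overview

1. The side-chain enone carbonyl is unmasked last from a 1,3-dithiane; the exocyclic diene comes from Wittig methylenation of a bicyclic enone.
2. The bicyclic enone comes from a Robinson annulation (ring A is formed last) on a 2,4,5-trisubstituted cyclohexanone (ring B) that already carries both acetates.
3. The ring B ketone comes from a bicyclic mixed ketal: axial alcohol by bulky hydride, C-methyl centre by conjugate reduction and equilibration.
4. The side-chain C–C(=O) bond comes from Felkin-controlled addition of a lithiated 3-methylbut-2-enal dithiane to an α-methyl aldehyde.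
5. That aldehyde comes from a new amine-catalysed asymmetric Michael addition of propanal to a quinone monoketal; ring B is the dearomatised ring of 4-methoxy-2-methylphenol.

Assumption: dienone 2 and dithiane 7 are made, not bought; the ketal carbon of 11, 12 and 13 is drawn as the cis-fused epimer, the other epimer reacts alike and both converge in step 6.

## Route

Step 1
Reactants: 1 4-methoxy-2-methylphenol
Product: 2 4,4-dimethoxy-2-methylcyclohexa-2,5-dien-1-one
Conditions: PhI(OAc)2 (1.1 equiv), MeOH, 0 °C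
Reagents that add atoms: methanol, CO
Why: Oxidative dearomatisation of a para-methoxyphenol in methanol gives the quinone monoketal reliably, and no stereocentre is formed.

Step 2
Reactants: 2 4,4-dimethoxy-2-methylcyclohexa-2,5-dien-1-one; 3 propanal
Product: 4 (2S)-2-[(1S)-2,2-dimethoxy-4-methyl-5-oxocyclohex-3-en-1-yl]propanal
Conditions: (R)-2-[diphenyl(trimethylsilyloxy)methyl]pyrrolidine (20 mol%), ethyl 3,4-dihydroxybenzoate (20 mol%), 3 (3 equiv), toluene, 4 °C; filtration through Et3N-washed silica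
Reagents that add atoms: none
Why: Proposed new method: an intermolecular enamine Michael addition of a linear aldehyde to an unsymmetrical quinone monoketal that keeps the new sp3 ring centre (no rearomatisation), in which the anti-enamine of propanal attacks, through the face not shielded by the CPh2OSiMe3 group, the only β-carbon whose enone has no α-substituent (C5 of 2) while the catechol co-catalyst activates the dienone carbonyl by double hydrogen bonding; an acyclic synclinal transition state with the carbonyl near the enamine nitrogen is expected to give the (S) centre at the aldehyde α-carbon from the (R) catalyst and, because the acceptor alkene is cis inside the ring, the (S) centre at the ring carbon; the closest known reactions are the diarylprolinol-silyl-ether-catalysed Michael addition of aldehydes to nitroalkenes and vinyl ketones and the intramolecular desymmetrising aldehyde-to-cyclohexadienone Michael cyclisation.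

Step 3
Reactants: 5 3-methylbut-2-enal; 6 propane-1,3-dithiol
Product: 7 2-(2-methylprop-1-en-1-yl)-1,3-dithiane
Conditions: BF3·OEt2 (10 mol%), CH2Cl2, −20 °C
Reagents that add atoms: none
Why: Lewis-acid-catalysed thioacetalisation of an aldehyde is routine and gives the Corey–Seebach acyl-anion precursor without any stereocentre.

Step 4
Reactants: 7 2-(2-methylprop-1-en-1-yl)-1,3-dithiane; 4 (2S)-2-[(1S)-2,2-dimethoxy-4-methyl-5-oxocyclohex-3-en-1-yl]propanal
Product: 9 (5S)-5-{(1R,2S)-1-hydroxy-1-[2-(2-methylprop-1-en-1-yl)-1,3-dithian-2-yl]propan-2-yl}-4,4-dimethoxy-2-methylcyclohex-2-en-1-one, via lithiated dithiane 8 (not isolated)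
Conditions: n-BuLi (1.15 equiv), THF, −30 °C; then 4, −78 °C; H2O quench; Et3N-washed silica
Reagents that add atoms: none
Why: In this Corey–Seebach umpolung the lithiated alkenyl dithiane adds through its α-carbon (the γ-carbon carries two methyl groups) to the aldehyde much faster than to the enone at −78 °C, and Felkin–Anh control by the α-methyl centre (ring carbon as the large group) sets the carbinol centre syn to that methyl group, which is the (R) configuration required.

Step 5
Reactants: 9 (5S)-5-{(1R,2S)-1-hydroxy-1-[2-(2-methylprop-1-en-1-yl)-1,3-dithian-2-yl]propan-2-yl}-4,4-dimethoxy-2-methylcyclohex-2-en-1-one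
Product: 12 (2R,3S,3aS,6S,7aS)-7a-methoxy-3,6-dimethyl-2-[2-(2-methylprop-1-en-1-yl)-1,3-dithian-2-yl]hexahydro-1-benzofuran-5(2H)-one, via saturated hydroxy ketal 10 (not isolated), via 6-epimeric ketal 11 (not isolated)
Conditions: [(Ph3P)CuH]6 (0.4 equiv), H2O, benzene, 23 °C; then PPTS (10 mol%), 4 Å MS, CH2Cl2, 23 °C; then NaOMe (0.3 equiv), MeOH, 23 °C
Reagents that add atoms: none
Why: Conjugate reduction with Stryker's reagent removes the acid-sensitive (aromatisation-prone) enone while tolerating thioacetal, alkene and hydroxyl, acid-catalysed transketalisation then ties the γ-hydroxyl to the ketal carbon, and base epimerisation α to the ketone places the methyl group equatorial and trans to the side-chain-bearing ring carbon, because the epimer must either hold methyl syn-axial to a ketal oxygen or flip the bicycle so that the methoxy group and the side-chain bond are both axial (an estimated 8:1 or better, minor epimer removed by chromatography).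

Step 6
Reactants: 12 (2R,3S,3aS,6S,7aS)-7a-methoxy-3,6-dimethyl-2-[2-(2-methylprop-1-en-1-yl)-1,3-dithian-2-yl]hexahydro-1-benzofuran-5(2H)-one
Product: 14 (2S,4R,5S)-4-hydroxy-2-{(1R,2S)-1-hydroxy-1-[2-(2-methylprop-1-en-1-yl)-1,3-dithian-2-yl]propan-2-yl}-5-methylcyclohexan-1-one, via ketal alcohol 13 (not isolated)
Conditions: LiBH(s-Bu)3 (1.5 equiv), THF, −78 °C; then 1 M HCl, THF, 23 °C
Reagents that add atoms: water, O
Why: The bulky hydride attacks the cyclohexanone from the equatorial direction and gives the axial alcohol cis to the adjacent equatorial methyl group (the (R) carbinol), and aqueous acid then hydrolyses the mixed ketal to free the ring ketone and the side-chain hydroxyl.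

Step 7
Reactants: 14 (2S,4R,5S)-4-hydroxy-2-{(1R,2S)-1-hydroxy-1-[2-(2-methylprop-1-en-1-yl)-1,3-dithian-2-yl]propan-2-yl}-5-methylcyclohexan-1-one
Product: 15 (1R,2S,5S)-5-{(1R,2S)-1-acetoxy-1-[2-(2-methylprop-1-en-1-yl)-1,3-dithian-2-yl]propan-2-yl}-2-methyl-4-oxocyclohexyl acetate
Conditions: Ac2O (5 equiv), pyridine, DMAP (20 mol%), CH2Cl2, 40 °C
Reagents that add atoms: acetic anhydride, CC(=O)OC(C)=O
Why: DMAP-catalysed acylation esterifies both secondary alcohols, which installs the two acetates of the target and removes the free γ-hydroxyl that could otherwise add to the enone made in the next step, without touching any stereocentre.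

Step 8
Reactants: 15 (1R,2S,5S)-5-{(1R,2S)-1-acetoxy-1-[2-(2-methylprop-1-en-1-yl)-1,3-dithian-2-yl]propan-2-yl}-2-methyl-4-oxocyclohexyl acetate; 16 but-3-en-2-one
Product: 19 (1R,2S)-2-[(1S,3R,4S,4aS)-3-acetoxy-4-methyl-7-oxo-1,2,3,4,4a,5,6,7-octahydronaphthalen-1-yl]-1-[2-(2-methylprop-1-en-1-yl)-1,3-dithian-2-yl]propyl acetate, via pyrrolidine enamine 17 (not isolated), via 1,5-diketone 18 (not isolated)
Conditions: pyrrolidine (1.5 equiv), TsOH (2 mol%), benzene, reflux (Dean–Stark); then 16 (1.5 equiv), 23 °C to reflux; then NaOAc, AcOH, H2O, reflux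
Reagents that add atoms: none
Why: In this Stork enamine Robinson annulation the enamine forms on the less substituted methylene side of the ketone, Michael addition to but-3-en-2-one and intramolecular aldol condensation close ring A as the conjugated enone, and the ring-fusion centre settles under thermodynamic control with the new ring bond equatorial (cis to the side chain, trans to methyl) because the methyl and acetoxy centres are already fixed.

Step 9
Reactants: 19 (1R,2S)-2-[(1S,3R,4S,4aS)-3-acetoxy-4-methyl-7-oxo-1,2,3,4,4a,5,6,7-octahydronaphthalen-1-yl]-1-[2-(2-methylprop-1-en-1-yl)-1,3-dithian-2-yl]propyl acetate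
Product: 20 (1R,2S)-2-[(1S,3R,4S,4aS)-3-acetoxy-4-methyl-7-methylidene-1,2,3,4,4a,5,6,7-octahydronaphthalen-1-yl]-1-[2-(2-methylprop-1-en-1-yl)-1,3-dithian-2-yl]propyl acetate
Conditions: Ph3PCH3Br (2.0 equiv), KN(SiMe3)2 (1.9 equiv), THF, 0 °C; then 19, −20 to 0 °C
Reagents that add atoms: methyltriphenylphosphonium bromide, C[P+](c1ccccc1)(c1ccccc1)c1ccccc1.[Br-]
Why: Wittig methylenation with the salt-free ylide turns the only ketone present into the exocyclic methylene of the conjugated diene, the acetates and the dithiane tolerate the ylide at or below 0 °C, and no stereocentre is touched.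

Step 10
Reactants: 20 (1R,2S)-2-[(1S,3R,4S,4aS)-3-acetoxy-4-methyl-7-methylidene-1,2,3,4,4a,5,6,7-octahydronaphthalen-1-yl]-1-[2-(2-methylprop-1-en-1-yl)-1,3-dithian-2-yl]propyl acetate
Product: 21 (2S,3R)-2-[(1S,3R,4S,4aS)-3-acetoxy-4-methyl-7-methylidene-1,2,3,4,4a,5,6,7-octahydronaphthalen-1-yl]-6-methyl-4-oxohept-5-en-3-yl acetate
Conditions: MeI (15 equiv), CaCO3 (5 equiv), MeCN/H2O (9:1), 45 °C
Reagents that add atoms: water, O
Why: Alkylative dithiane hydrolysis (S-methylation, then water attack on the thionium ion, buffered by CaCO3) unmasks the enone carbonyl under near-neutral conditions that leave the diene, both acetates and the epimerisable α-acetoxy centre intact.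

## Compound list

1 | 4-methoxy-2-methylphenol | COc1ccc(O)c(C)c1 | starting material
2 | 4,4-dimethoxy-2-methylcyclohexa-2,5-dien-1-one | COC1(OC)C=CC(=O)C(C)=C1 | intermediate
3 | propanal | CCC=O | starting material
4 | (2S)-2-[(1S)-2,2-dimethoxy-4-methyl-5-oxocyclohex-3-en-1-yl]propanal | COC1(OC)C=C(C)C(=O)C[C@H]1[C@H](C)C=O | intermediate
5 | 3-methylbut-2-enal | CC(C)=CC=O | starting material
6 | propane-1,3-dithiol | SCCCS | starting material
7 | 2-(2-methylprop-1-en-1-yl)-1,3-dithiane | CC(C)=CC1SCCCS1 | intermediate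
8 | 2-lithio-2-(2-methylprop-1-en-1-yl)-1,3-dithiane | [Li]C1(C=C(C)C)SCCCS1 | intermediate
9 | (5S)-5-{(1R,2S)-1-hydroxy-1-[2-(2-methylprop-1-en-1-yl)-1,3-dithian-2-yl]propan-2-yl}-4,4-dimethoxy-2-methylcyclohex-2-en-1-one | COC1(OC)C=C(C)C(=O)C[C@H]1[C@H](C)[C@@H](O)C2(C=C(C)C)SCCCS2 | intermediate
10 | (5S)-5-{(1R,2S)-1-hydroxy-1-[2-(2-methylprop-1-en-1-yl)-1,3-dithian-2-yl]propan-2-yl}-4,4-dimethoxy-2-methylcyclohexan-1-one (mixture of epimers at the methyl-bearing C2, left undefined) | COC1(OC)CC(C)C(=O)C[C@H]1[C@H](C)[C@@H](O)C2(C=C(C)C)SCCCS2 | intermediate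
11 | (2R,3S,3aS,6R,7aS)-7a-methoxy-3,6-dimethyl-2-[2-(2-methylprop-1-en-1-yl)-1,3-dithian-2-yl]hexahydro-1-benzofuran-5(2H)-one | CO[C@]12C[C@@H](C)C(=O)C[C@H]1[C@H](C)[C@@H](O2)C3(C=C(C)C)SCCCS3 | intermediate
12 | (2R,3S,3aS,6S,7aS)-7a-methoxy-3,6-dimethyl-2-[2-(2-methylprop-1-en-1-yl)-1,3-dithian-2-yl]hexahydro-1-benzofuran-5(2H)-one | CO[C@]12C[C@H](C)C(=O)C[C@H]1[C@H](C)[C@@H](O2)C3(C=C(C)C)SCCCS3 | intermediate
13 | (2R,3S,3aS,5R,6S,7aS)-7a-methoxy-3,6-dimethyl-2-[2-(2-methylprop-1-en-1-yl)-1,3-dithian-2-yl]octahydro-1-benzofuran-5-ol | CO[C@]12C[C@H](C)[C@H](O)C[C@H]1[C@H](C)[C@@H](O2)C3(C=C(C)C)SCCCS3 | intermediate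
14 | (2S,4R,5S)-4-hydroxy-2-{(1R,2S)-1-hydroxy-1-[2-(2-methylprop-1-en-1-yl)-1,3-dithian-2-yl]propan-2-yl}-5-methylcyclohexan-1-one | O=C1C[C@H](C)[C@H](O)C[C@H]1[C@H](C)[C@@H](O)C2(C=C(C)C)SCCCS2 | intermediate
15 | (1R,2S,5S)-5-{(1R,2S)-1-acetoxy-1-[2-(2-methylprop-1-en-1-yl)-1,3-dithian-2-yl]propan-2-yl}-2-methyl-4-oxocyclohexyl acetate | O=C1C[C@H](C)[C@H](OC(C)=O)C[C@H]1[C@H](C)[C@@H](OC(C)=O)C2(C=C(C)C)SCCCS2 | intermediate
16 | but-3-en-2-one | CC(=O)C=C | starting material
17 | (1R,2S,5S)-5-{(1R,2S)-1-acetoxy-1-[2-(2-methylprop-1-en-1-yl)-1,3-dithian-2-yl]propan-2-yl}-2-methyl-4-(pyrrolidin-1-yl)cyclohex-3-en-1-yl acetate | N1(CCCC1)C2=C[C@H](C)[C@H](OC(C)=O)C[C@H]2[C@H](C)[C@@H](OC(C)=O)C3(C=C(C)C)SCCCS3 | intermediate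
18 | (1R,2S,3S,5S)-5-{(1R,2S)-1-acetoxy-1-[2-(2-methylprop-1-en-1-yl)-1,3-dithian-2-yl]propan-2-yl}-2-methyl-4-oxo-3-(3-oxobutyl)cyclohexyl acetate | O=C1[C@@H](CCC(C)=O)[C@H](C)[C@H](OC(C)=O)C[C@H]1[C@H](C)[C@@H](OC(C)=O)C2(C=C(C)C)SCCCS2 | intermediate
19 | (1R,2S)-2-[(1S,3R,4S,4aS)-3-acetoxy-4-methyl-7-oxo-1,2,3,4,4a,5,6,7-octahydronaphthalen-1-yl]-1-[2-(2-methylprop-1-en-1-yl)-1,3-dithian-2-yl]propyl acetate | O=C1C=C2[C@@H](CC1)[C@H](C)[C@H](OC(C)=O)C[C@H]2[C@H](C)[C@@H](OC(C)=O)C3(C=C(C)C)SCCCS3 | intermediate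
20 | (1R,2S)-2-[(1S,3R,4S,4aS)-3-acetoxy-4-methyl-7-methylidene-1,2,3,4,4a,5,6,7-octahydronaphthalen-1-yl]-1-[2-(2-methylprop-1-en-1-yl)-1,3-dithian-2-yl]propyl acetate | C=C1C=C2[C@@H](CC1)[C@H](C)[C@H](OC(C)=O)C[C@H]2[C@H](C)[C@@H](OC(C)=O)C3(C=C(C)C)SCCCS3 | intermediate
21 | (2S,3R)-2-[(1S,3R,4S,4aS)-3-acetoxy-4-methyl-7-methylidene-1,2,3,4,4a,5,6,7-octahydronaphthalen-1-yl]-6-methyl-4-oxohept-5-en-3-yl acetate | C=C1C=C2[C@@H](CC1)[C@H](C)[C@H](OC(C)=O)C[C@H]2[C@H](C)[C@@H](OC(C)=O)C(=O)C=C(C)C | target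

## Step count and risks

Total step count: 10. Longest linear sequence: 9 (steps 1, 2 and 4 to 10; step 3 makes the dithiane reagent).

The three steps most likely to fail:

Step 2, the proposed new reaction. The β-carbon of 2 sits next to the quaternary ketal carbon and cyclic enones are poor enamine acceptors, so the addition may be slow or give the wrong relative configuration. The fallback sets out from 2 and comes back at 4. S-ethyl propanethioate is silylated (LiN(i-Pr)2, Me3SiCl, THF, −78 °C) to (Z)-1-(ethylsulfanyl)-1-(trimethylsilyloxy)prop-1-ene F1. F1 adds to 2 at −78 °C in a Mukaiyama–Michael reaction catalysed by a chiral oxazaborolidinium triflimide, a boron Lewis acid known to accept cyclic enones and to tolerate quinone monoketals. Buffered work-up gives S-ethyl (2S)-2-[(1S)-2,2-dimethoxy-4-methyl-5-oxocyclohex-3-en-1-yl]propanethioate F2, from which the minor epimer is separated. Fukuyama reduction (Et3SiH, Pd/C, acetone, 23 °C) then converts the thioester into aldehyde 4.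

Step 5, the ring methyl centre. It rests on a thermodynamic preference that I estimate at roughly 1 kcal/mol for the cis-fused ketal and much more for the trans-fused one, so the ratio may be only moderate. The fallback sets out from 9 and comes back at 12 and replaces equilibration by enzyme control. An ene-reductase of the Old Yellow Enzyme family (NADPH recycled with glucose and glucose dehydrogenase, pH 7 buffer, DMSO cosolvent; an enantiocomplementary panel is screened) reduces the 2-methylcyclohex-2-enone unit of 9 by anti addition of hydride and proton. This gives the single epimer (2S,5S)-5-{(1R,2S)-1-hydroxy-1-[2-(2-methylprop-1-en-1-yl)-1,3-dithian-2-yl]propan-2-yl}-4,4-dimethoxy-2-methylcyclohexan-1-one F3. PPTS with 4 Å MS in CH2Cl2 then closes the bicyclic ketal to 12 without base treatment.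

Step 8, the Robinson annulation. The ketone of 15 is flanked by a branched side chain, so enamine formation may be slow, and hot pyrrolidine may attack the acetates. The fallback sets out from 15 and comes back at 19. Kinetic enolisation on the methylene side with LiN(i-Pr)2 in the presence of Me3SiCl (THF, −78 °C) gives (1R,2S,5S)-5-{(1R,2S)-1-acetoxy-1-[2-(2-methylprop-1-en-1-yl)-1,3-dithian-2-yl]propan-2-yl}-2-methyl-4-(trimethylsilyloxy)cyclohex-3-en-1-yl acetate F4. Mukaiyama–Michael addition of F4 to 16 (BF3·OEt2, CH2Cl2, −78 °C) gives diketone 18, now isolated, and pyrrolidinium acetate in warm benzene cyclises and dehydrates it to 19.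

## Further compounds

F1 | step 2 | (Z)-1-(ethylsulfanyl)-1-(trimethylsilyloxy)prop-1-ene | C/C=C(\SCC)O[Si](C)(C)C
F2 | step 2 | S-ethyl (2S)-2-[(1S)-2,2-dimethoxy-4-methyl-5-oxocyclohex-3-en-1-yl]propanethioate | COC1(OC)C=C(C)C(=O)C[C@H]1[C@H](C)C(=O)SCC
F3 | step 5 | (2S,5S)-5-{(1R,2S)-1-hydroxy-1-[2-(2-methylprop-1-en-1-yl)-1,3-dithian-2-yl]propan-2-yl}-4,4-dimethoxy-2-methylcyclohexan-1-one | COC1(OC)C[C@H](C)C(=O)C[C@H]1[C@H](C)[C@@H](O)C2(C=C(C)C)SCCCS2
F4 | step 8 | (1R,2S,5S)-5-{(1R,2S)-1-acetoxy-1-[2-(2-methylprop-1-en-1-yl)-1,3-dithian-2-yl]propan-2-yl}-2-methyl-4-(trimethylsilyloxy)cyclohex-3-en-1-yl acetate | C[Si](C)(C)OC1=C[C@H](C)[C@H](OC(C)=O)C[C@H]1[C@H](C)[C@@H](OC(C)=O)C2(C=C(C)C)SCCCS2
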